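Retrosynthesis: the C8 ester is cut first, then the C1–C10 bond of the ten-membered ring (C1 acyl radical onto a C8 propenyl ketone), then C7–C8, the lactone bonds (C6–O, C11–C12) together with a C7–I handle, C6–C7, and C2–C3.
Enabling feature: in the C1–C10 ring the C1 ketone and the C8 oxygen are 1,4-related through C10(Me)–C9, so with C8 as a ketone the C9=C10 bond is an enone that accepts a C1 acyl radical at C10. The trans C4–C5 epoxide and the butenolide ring (C6, C7, C11, C12, O) disfavour closure to smaller rings.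
Forward order: a C1–C6 epoxy aldehyde chain is made, the butenolide ring is closed on C6, the crotonoyl unit is attached at C7, the ten-membered carbocycle is closed, and the separately made C8 side chain is esterified on last.
Stereochemistry: C3 (temporary) from Brown allylation; C4 and C5 from Sharpless epoxidation; C6 from Felkin–Anh alkynylation followed by invertive carbonylation–iodolactonisation; C10 from the macrocyclisation; C8 from Luche reduction; the Z side-chain alkene from syn carbocupration.
Key step: step 17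

Remark: germacrane numbering is used (C1–C10 carbocycle, C11–C13 lactone carbons and acetoxymethyl carbon, C14 and C15 methyl groups). C3 is carried as the R silyl ether: it ends as a ketone, and this epimer is the matched one for the epoxidation.

Step 1
Reactants: 1 prenyl acetate
Product: 2 (2E)-4-acetoxy-2-methylbut-2-enal
Conditions: SeO2 (1.1 equiv), 1,4-dioxane, trace H2O, 80 °C
Reagents that add atoms: selenium dioxide O=[Se]=O
Why: Riley allylic oxidation with SeO2 (ene reaction, then [2,3]-shift) attacks the E methyl group of the trisubstituted alkene and should give the E enal, which places the future C3 and C6 trans across C4=C5.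

Step 2
Reactants: 2 (2E)-4-acetoxy-2-methylbut-2-enal
Product: 3 (2E,4R)-4-hydroxy-3-methylhepta-2,6-dien-1-yl acetate
Conditions: (+)-Ipc2BOMe [the enantiomer made from (−)-α-pinene], allylMgBr, Et2O, −78 °C to rt; then 2, −78 °C; H2O2, pH 7 buffer
Reagents that add atoms: allylmagnesium bromide C=CC[Mg]Br
Why: Brown allylboration through a chair-like six-membered transition state is reagent-controlled, should add the allyl group 1,2 to the Re face of the enal to set C3 as R, and does not touch the acetate.

Step 3
Reactants: 3 (2E,4R)-4-hydroxy-3-methylhepta-2,6-dien-1-yl acetate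
Product: 4 [(2R,3R)-3-[(1R)-1-hydroxybut-3-en-1-yl]-3-methyloxiran-2-yl]methyl acetate
Conditions: Ti(OiPr)4 (cat.), D-(−)-diisopropyl tartrate, t-BuOOH, 4 Å molecular sieves, CH2Cl2, −20 °C
Reagents that add atoms: tert-butyl hydroperoxide CC(C)(C)OO
Why: Sharpless asymmetric epoxidation of a secondary allylic alcohol in its matched sense (the R carbinol is the fast-reacting enantiomer with the D-tartrate) should deliver oxygen anti to the C3 hydroxyl, which sets C4 and C5, upgrades the enantiomeric purity and leaves the isolated terminal alkene alone.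

Step 4
Reactants: 4 [(2R,3R)-3-[(1R)-1-hydroxybut-3-en-1-yl]-3-methyloxiran-2-yl]methyl acetate
Product: 5 [(2R,3S)-3-[(1R)-1-(tert-butyldimethylsilyloxy)but-3-en-1-yl]-3-methyloxiran-2-yl]methyl acetate
Conditions: TBSOTf, 2,6-lutidine, CH2Cl2, −78 °C
Reagents that add atoms: tert-butyldimethylsilyl triflate CC(C)(C)[Si](C)(C)OS(=O)(=O)C(F)(F)F
Why: O-silylation of the hindered secondary alcohol with a silyl triflate and a hindered pyridine base is fast at low temperature and should spare the epoxide and the acetate.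

Step 5
Reactants: 5 [(2R,3S)-3-[(1R)-1-(tert-butyldimethylsilyloxy)but-3-en-1-yl]-3-methyloxiran-2-yl]methyl acetate
Product: 6 [(2R,3S)-3-[(1R)-1-(tert-butyldimethylsilyloxy)but-3-en-1-yl]-3-methyloxiran-2-yl]methanol
Conditions: K2CO3 (cat.), MeOH, 0 °C
Reagents that add atoms: none
Why: Base-catalysed transesterification (methanolysis) removes the primary acetate, and the trisubstituted epoxide is the favoured side of any Payne equilibrium.

Step 6
Reactants: 6 [(2R,3S)-3-[(1R)-1-(tert-butyldimethylsilyloxy)but-3-en-1-yl]-3-methyloxiran-2-yl]methanol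
Product: 7 (2S,3S)-3-[(1R)-1-(tert-butyldimethylsilyloxy)but-3-en-1-yl]-3-methyloxirane-2-carbaldehyde
Conditions: Dess–Martin periodinane, CH2Cl2, 0 °C to rt
Reagents that add atoms: none
Why: Dess–Martin oxidation should give the C6 epoxy aldehyde under near-neutral conditions without epimerising C5.

Step 7
Reactants: 7 (2S,3S)-3-[(1R)-1-(tert-butyldimethylsilyloxy)but-3-en-1-yl]-3-methyloxirane-2-carbaldehyde; 8 tert-butyldimethyl(prop-2-yn-1-yloxy)silane
Product: 10 anti propargylic alcohol (6R carbinol carrying the 4-silyloxybut-2-ynyl unit C7–C11–C13), via silyloxypropynyllithium 9 (not isolated)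
Conditions: 8, n-BuLi, THF, −78 °C; then 7, −78 °C; aq. NH4Cl
Reagents that add atoms: none
Why: 1,2-Addition of the lithium acetylide to the α,β-epoxy aldehyde should follow the Felkin–Anh model, reinforced by the methyl group cis to the formyl group on the epoxide, and give mainly the C6 carbinol anti to the epoxide oxygen, the epimer needed for the invertive lactone construction.

Step 8
Reactants: 10 anti propargylic alcohol
Product: 11 C6 methanesulfonate of 10
Conditions: MsCl, Et3N, CH2Cl2, −40 °C
Reagents that add atoms: methanesulfonyl chloride CS(=O)(=O)Cl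
Why: O-Sulfonylation does not touch the C6–O bond, so the configuration is retained.

Step 9
Reactants: 11 C6 methanesulfonate of 10
Product: 12 (aR)-2-[(tert-butyldimethylsilyloxy)methyl]-4-{(2R,3S)-3-[(1R)-1-(tert-butyldimethylsilyloxy)but-3-en-1-yl]-3-methyloxiran-2-yl}buta-2,3-dienoic acid
Conditions: Pd(PPh3)4 (5 mol %), CO (1 atm), 2,6-lutidine, THF/H2O, rt
Reagents that add atoms: carbon monoxide [C-]#[O+]; water O
Why: Palladium-catalysed hydroxycarbonylation of a propargylic mesylate (anti SN2′ attack of zerovalent palladium at C11, CO insertion into the allenylpalladium species, hydrolysis) should transfer the C6 configuration into the allene axis; the lutidine buffers the sulfonic acid, and a short contact time protects the epoxide, which becomes allylic only in the product.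

Step 10
Reactants: 12 allenic acid
Product: 13 (5R)-4-iodo-3-[(tert-butyldimethylsilyloxy)methyl]-5-{(2R,3S)-3-[(1R)-1-(tert-butyldimethylsilyloxy)but-3-en-1-yl]-3-methyloxiran-2-yl}furan-2(5H)-one
Conditions: I2, NaHCO3, MeCN/H2O, 0 °C
Reagents that add atoms: iodine II
Why: Iodolactonisation of the 2,3-allenoic acid is a 5-endo anti addition across C6=C7 that should turn the axial chirality into the C6 centre with net inversion relative to 11, giving the C6–O bond syn to the epoxide oxygen as in the target and a C7 iodide as handle.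

Step 11
Reactants: 13 iodobutenolide with C13 silyl ether
Product: 15 C13 acetate of the iodobutenolide, via C13 alcohol 14 (not isolated)
Conditions: HF·pyridine, pyridine, THF, 0 °C; then Ac2O, DMAP, 0 °C to rt
Reagents that add atoms: acetic anhydride CC(=O)OC(C)=O
Why: Fluoride-mediated desilylation with buffered HF·pyridine should cleave the primary allylic silyl ether well before the hindered secondary one at C3, and O-acetylation in the same flask installs the C13 acetate before a C8 carbonyl exists, which avoids hemiketal and furan formation from a free C13 alcohol.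

Step 12
Reactants: 15 C13 acetate of the iodobutenolide; 16 crotonaldehyde
Product: 17 C8 allylic alcohol (15 with iodine replaced by a (2E)-1-hydroxybut-2-en-1-yl group, both C8 epimers)
Conditions: CrCl2, NiCl2 (2 mol %), DMF, rt
Reagents that add atoms: none
Why: Nozaki–Hiyama–Kishi coupling (insertion of zerovalent nickel into the electron-poor vinyl iodide, transfer to trivalent chromium, 1,2-addition to the enal) should form C7–C8 while tolerating lactone, acetate, epoxide and silyl ether; the C8 configuration is of no consequence here.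

Step 13
Reactants: 17 C8 allylic alcohol
Product: 18 [(5S)-4-[(2E)-but-2-enoyl]-5-{(2R,3S)-3-[(1R)-1-(tert-butyldimethylsilyloxy)but-3-en-1-yl]-3-methyloxiran-2-yl}-2-oxo-2,5-dihydrofuran-3-yl]methyl acetate
Conditions: Dess–Martin periodinane, CH2Cl2, 0 °C
Reagents that add atoms: none
Why: Dess–Martin oxidation of the doubly allylic alcohol should give the cross-conjugated C8 ketone under neutral conditions and converge both C8 epimers.

Step 14
Reactants: 18 C8 propenyl ketone with terminal alkene
Product: 19 C1 aldehyde (18 with the CH=CH2 terminus cleaved to CHO)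
Conditions: OsO4 (2 mol %), NaIO4, 2,6-lutidine, 1,4-dioxane/H2O, rt
Reagents that add atoms: osmium tetroxide O=[Os](=O)(=O)=O; sodium periodate [Na+].[O-]I(=O)(=O)=O
Why: Lemieux–Johnson cleavage should be chemoselective because OsO4 dihydroxylates the electron-rich monosubstituted alkene far faster than the enone alkene or the tetrasubstituted butenolide alkene, and periodate then cleaves the diol.

Step 15
Reactants: 19 C1 aldehyde
Product: 20 (3R)-3-{(2S,3R)-3-[(2S)-4-(acetoxymethyl)-3-[(2E)-but-2-enoyl]-5-oxo-2,5-dihydrofuran-2-yl]-2-methyloxiran-2-yl}-3-(tert-butyldimethylsilyloxy)propanoic acid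
Conditions: NaClO2, NaH2PO4, 2-methyl-2-butene, t-BuOH/H2O, 0 °C
Reagents that add atoms: sodium chlorite [Na+].[O-]Cl=O
Why: Pinnick oxidation converts the aldehyde to the acid at buffered pH with a chlorine scavenger, which should spare enone, epoxide and silyl ether; the acid is used at once so that it cannot open the C4–C5 epoxide to a γ-lactone.

Step 16
Reactants: 20 C1 carboxylic acid
Product: 21 Se-phenyl (3R)-3-{(2S,3R)-3-[(2S)-4-(acetoxymethyl)-3-[(2E)-but-2-enoyl]-5-oxo-2,5-dihydrofuran-2-yl]-2-methyloxiran-2-yl}-3-(tert-butyldimethylsilyloxy)propaneselenoate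
Conditions: N-(phenylseleno)phthalimide, Bu3P (premixed), CH2Cl2, −30 °C
Reagents that add atoms: N-(phenylseleno)phthalimide O=C1N([Se]c2ccccc2)C(=O)c2ccccc12
Why: Phosphine-mediated redox condensation (acyloxyphosphonium formation, then attack of phenylselenolate) makes selenoesters at low temperature from acids that carry enone acceptors.

Step 17
Reactants: 21 C1 phenylselenoester with the C8 (E)-propenyl ketone
Product: 22 (3R,4S,5R,6S,10S)-13-acetoxy-3-(tert-butyldimethylsilyloxy)-4,5-epoxy-1,8-dioxogermacr-7(11)-en-12,6-olide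
Conditions: Bu3SnH (1.3 equiv) and AIBN (0.2 equiv) by syringe pump over 8 h, benzene (2 mM in 21), 80 °C
Reagents that add atoms: none
Why: The tributylstannyl radical abstracts the phenylseleno group from C1, and the nucleophilic acyl radical adds to C10, the β-carbon of the E-propenyl ketone, to give a C9 α-keto radical that takes hydrogen from Bu3SnH and carries the chain. The closest known reaction type is the tin hydride-mediated acyl radical macrocyclisation of acyl selenides onto enones and enoates, which gives macrocyclic 1,4-dicarbonyl compounds. The ring should close in the 10-endo-trig mode, because closure onto the butenolide alkene would need a seven- or eight-membered ring that holds the trans-epoxide and would be attack on a tetrasubstituted alkene. The new C10 centre is set by the enone face that the acyl radical reaches in the folded chain, whose turn is fixed by the trans-epoxide and the lactone-bearing C6 centre with the methyl group pointing outward; S is the expected configuration and, being α to the C1 ketone, it can be corrected by equilibration. The step needs cyclisation to outrun reduction of the acyl radical and loss of CO: slow stannane addition at high dilution keeps the hydride concentration low, and decarbonylation would give only an unstabilised primary C2 radical.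

Step 18
Reactants: 22 ten-membered 1,8-diketone
Product: 23 (3R,4S,5R,6S,8S,10S)-13-acetoxy-3-(tert-butyldimethylsilyloxy)-4,5-epoxy-8-hydroxy-1-oxogermacr-7(11)-en-12,6-olide
Conditions: NaBH4, CeCl3·7H2O, MeOH, −78 °C
Reagents that add atoms: none
Why: Luche reduction is selective for the conjugated C8 ketone over the saturated α-branched C1 ketone, and hydride attack on the exposed peripheral face of the ten-membered ring is expected to give the 8S alcohol.

Step 19
Reactants: 24 prop-2-yn-1-ol
Product: 25 1-methoxy-4-[(prop-2-yn-1-yloxy)methyl]benzene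
Conditions: NaH, 4-methoxybenzyl chloride, Bu4NI (cat.), THF, 0 °C to rt
Reagents that add atoms: 4-methoxybenzyl chloride COc1ccc(CCl)cc1
Why: Williamson etherification of the sodium alkoxide with the benzylic chloride gives the PMB ether.

Step 20
Reactants: 25 1-methoxy-4-[(prop-2-yn-1-yloxy)methyl]benzene
Product: 27 methyl 4-[(4-methoxybenzyl)oxy]but-2-ynoate, via PMB-oxypropynyllithium 26 (not isolated)
Conditions: n-BuLi, THF, −78 °C; then ClCO2Me
Reagents that add atoms: methyl chloroformate COC(Cl)=O
Why: C-Acylation of the lithium acetylide with the chloroformate gives the ynoate.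

Step 21
Reactants: 27 methyl 4-[(4-methoxybenzyl)oxy]but-2-ynoate
Product: 28 methyl (2Z)-4-[(4-methoxybenzyl)oxy]-3-methylbut-2-enoate
Conditions: Me2CuLi (from MeLi and CuI), THF, −78 °C; then MeOH
Reagents that add atoms: lithium dimethylcuprate [Li+].C[Cu-]C
Why: Syn carbocupration of the ynoate at −78 °C and protonation with retention place the new methyl group cis to the α-hydrogen, so the protected hydroxymethyl group ends cis to the ester (Z).

Step 22
Reactants: 28 methyl (2Z)-4-[(4-methoxybenzyl)oxy]-3-methylbut-2-enoate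
Product: 29 (2Z)-4-[(4-methoxybenzyl)oxy]-3-methylbut-2-enoic acid
Conditions: LiOH, THF/H2O, rt; then dilute HCl
Reagents that add atoms: lithium hydroxide [Li+].[OH-]
Why: Saponification of the methyl ester does not affect the benzylic ether or the alkene geometry.

Step 23
Reactants: 23 8S alcohol; 29 (2Z)-4-[(4-methoxybenzyl)oxy]-3-methylbut-2-enoic acid
Product: 31 C8 ester of 23 with the PMB-protected side chain, via mixed anhydride 30 (not isolated)
Conditions: 29, 2,4,6-trichlorobenzoyl chloride, Et3N, THF, rt; then 23, DMAP, toluene, rt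
Reagents that add atoms: none
Why: Yamaguchi esterification through the mixed anhydride and DMAP should acylate the hindered allylic C8 alcohol with retention at C8 and without isomerising the Z enoate.

Step 24
Reactants: 31 C8 ester with C3 silyl ether
Product: 32 C3 alcohol (31 with the silyl ether cleaved)
Conditions: HF·pyridine, pyridine, THF, 0 °C to rt
Reagents that add atoms: none
Why: Fluoride-mediated desilylation with buffered HF·pyridine should remove the C3 silyl ether without opening the epoxide or cleaving the esters and the PMB ether.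

Step 25
Reactants: 32 C3 alcohol
Product: 33 C3 ketone (PMB ether of the target)
Conditions: Dess–Martin periodinane (1.2 equiv), CH2Cl2, 0 °C
Reagents that add atoms: none
Why: Dess–Martin oxidation of the β-hydroxy ketone should give the 1,3-diketone, which is also the α,β-epoxy ketone, and a small excess of oxidant avoids over-oxidation at C2.

Step 26
Reactants: 33 PMB ether of the target
Product: 34 CNP0295642.1
Conditions: DDQ, CH2Cl2/pH 7 buffer, 0 °C
Reagents that add atoms: none
Why: Oxidative cleavage of the p-methoxybenzyl ether with DDQ is neutral and should spare the epoxy diketone, the acetate and the Z hydroxy enoate, which could lactonise under acid or base.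

Compound list
1 | prenyl acetate (3-methylbut-2-en-1-yl acetate) | CC(C)=CCOC(C)=O | starting material
2 | (2E)-4-acetoxy-2-methylbut-2-enal | CC(=O)OC/C=C(\C)C=O | intermediate
3 | (2E,4R)-4-hydroxy-3-methylhepta-2,6-dien-1-yl acetate | C=CC[C@@H](O)/C(C)=C/COC(C)=O | intermediate
4 | [(2R,3R)-3-[(1R)-1-hydroxybut-3-en-1-yl]-3-methyloxiran-2-yl]methyl acetate (C3 hydroxyl anti to the epoxide oxygen) | C=CC[C@@H](O)[C@@]1(C)O[C@@H]1COC(C)=O | intermediate
5 | [(2R,3S)-3-[(1R)-1-(tert-butyldimethylsilyloxy)but-3-en-1-yl]-3-methyloxiran-2-yl]methyl acetate | C=CC[C@@H](O[Si](C)(C)C(C)(C)C)[C@@]1(C)O[C@@H]1COC(C)=O | intermediate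
6 | [(2R,3S)-3-[(1R)-1-(tert-butyldimethylsilyloxy)but-3-en-1-yl]-3-methyloxiran-2-yl]methanol | C=CC[C@@H](O[Si](C)(C)C(C)(C)C)[C@@]1(C)O[C@@H]1CO | intermediate
7 | (2S,3S)-3-[(1R)-1-(tert-butyldimethylsilyloxy)but-3-en-1-yl]-3-methyloxirane-2-carbaldehyde | C=CC[C@@H](O[Si](C)(C)C(C)(C)C)[C@@]1(C)O[C@@H]1C=O | intermediate
8 | tert-butyldimethyl(prop-2-yn-1-yloxy)silane | C#CCO[Si](C)(C)C(C)(C)C | starting material
9 | [3-(tert-butyldimethylsilyloxy)prop-1-yn-1-yl]lithium | [Li]C#CCO[Si](C)(C)C(C)(C)C | intermediate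
10 | (1R)-4-(tert-butyldimethylsilyloxy)-1-{(2R,3S)-3-[(1R)-1-(tert-butyldimethylsilyloxy)but-3-en-1-yl]-3-methyloxiran-2-yl}but-2-yn-1-ol (C6 hydroxyl anti to the epoxide oxygen) | C=CC[C@@H](O[Si](C)(C)C(C)(C)C)[C@@]1(C)O[C@@H]1[C@H](O)C#CCO[Si](C)(C)C(C)(C)C | intermediate
11 | C6 methanesulfonate of 10 (same configuration) | C=CC[C@@H](O[Si](C)(C)C(C)(C)C)[C@@]1(C)O[C@@H]1[C@H](OS(C)(=O)=O)C#CCO[Si](C)(C)C(C)(C)C | intermediate
12 | (aR)-2-[(tert-butyldimethylsilyloxy)methyl]-4-{(2R,3S)-3-[(1R)-1-(tert-butyldimethylsilyloxy)but-3-en-1-yl]-3-methyloxiran-2-yl}buta-2,3-dienoic acid | C=CC[C@@H](O[Si](C)(C)C(C)(C)C)[C@@]1(C)O[C@@H]1C([H])=[C@]=C(CO[Si](C)(C)C(C)(C)C)C(=O)O | intermediate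
13 | (5R)-4-iodo-3-[(tert-butyldimethylsilyloxy)methyl]-5-{(2R,3S)-3-[(1R)-1-(tert-butyldimethylsilyloxy)but-3-en-1-yl]-3-methyloxiran-2-yl}furan-2(5H)-one (C6–O syn to the epoxide oxygen) | C=CC[C@@H](O[Si](C)(C)C(C)(C)C)[C@@]1(C)O[C@@H]1[C@H]2OC(=O)C(CO[Si](C)(C)C(C)(C)C)=C2I | intermediate
14 | (5R)-3-(hydroxymethyl)-4-iodo-5-{(2R,3S)-3-[(1R)-1-(tert-butyldimethylsilyloxy)but-3-en-1-yl]-3-methyloxiran-2-yl}furan-2(5H)-one | C=CC[C@@H](O[Si](C)(C)C(C)(C)C)[C@@]1(C)O[C@@H]1[C@H]2OC(=O)C(CO)=C2I | intermediate
15 | [(5R)-4-iodo-5-{(2R,3S)-3-[(1R)-1-(tert-butyldimethylsilyloxy)but-3-en-1-yl]-3-methyloxiran-2-yl}-2-oxo-2,5-dihydrofuran-3-yl]methyl acetate | C=CC[C@@H](O[Si](C)(C)C(C)(C)C)[C@@]1(C)O[C@@H]1[C@H]2OC(=O)C(COC(C)=O)=C2I | intermediate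
16 | crotonaldehyde [(E)-but-2-enal] | C/C=C/C=O | starting material
17 | [(5S)-5-{(2R,3S)-3-[(1R)-1-(tert-butyldimethylsilyloxy)but-3-en-1-yl]-3-methyloxiran-2-yl}-4-[(2E)-1-hydroxybut-2-en-1-yl]-2-oxo-2,5-dihydrofuran-3-yl]methyl acetate (both C8 epimers) | C=CC[C@@H](O[Si](C)(C)C(C)(C)C)[C@@]1(C)O[C@@H]1[C@H]2OC(=O)C(COC(C)=O)=C2C(O)/C=C/C | intermediate
18 | [(5S)-4-[(2E)-but-2-enoyl]-5-{(2R,3S)-3-[(1R)-1-(tert-butyldimethylsilyloxy)but-3-en-1-yl]-3-methyloxiran-2-yl}-2-oxo-2,5-dihydrofuran-3-yl]methyl acetate | C=CC[C@@H](O[Si](C)(C)C(C)(C)C)[C@@]1(C)O[C@@H]1[C@H]2OC(=O)C(COC(C)=O)=C2C(=O)/C=C/C | intermediate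
19 | [(5S)-4-[(2E)-but-2-enoyl]-5-{(2R,3S)-3-[(1R)-1-(tert-butyldimethylsilyloxy)-3-oxopropyl]-3-methyloxiran-2-yl}-2-oxo-2,5-dihydrofuran-3-yl]methyl acetate | O=CC[C@@H](O[Si](C)(C)C(C)(C)C)[C@@]1(C)O[C@@H]1[C@H]2OC(=O)C(COC(C)=O)=C2C(=O)/C=C/C | intermediate
20 | (3R)-3-{(2S,3R)-3-[(2S)-4-(acetoxymethyl)-3-[(2E)-but-2-enoyl]-5-oxo-2,5-dihydrofuran-2-yl]-2-methyloxiran-2-yl}-3-(tert-butyldimethylsilyloxy)propanoic acid | OC(=O)C[C@@H](O[Si](C)(C)C(C)(C)C)[C@@]1(C)O[C@@H]1[C@H]2OC(=O)C(COC(C)=O)=C2C(=O)/C=C/C | intermediate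
21 | Se-phenyl (3R)-3-{(2S,3R)-3-[(2S)-4-(acetoxymethyl)-3-[(2E)-but-2-enoyl]-5-oxo-2,5-dihydrofuran-2-yl]-2-methyloxiran-2-yl}-3-(tert-butyldimethylsilyloxy)propaneselenoate | O=C([Se]c1ccccc1)C[C@@H](O[Si](C)(C)C(C)(C)C)[C@@]1(C)O[C@@H]1[C@H]2OC(=O)C(COC(C)=O)=C2C(=O)/C=C/C | intermediate
22 | (3R,4S,5R,6S,10S)-13-acetoxy-3-(tert-butyldimethylsilyloxy)-4,5-epoxy-1,8-dioxogermacr-7(11)-en-12,6-olide | CC(=O)OCC1=C2C(=O)C[C@H](C)C(=O)C[C@@H](O[Si](C)(C)C(C)(C)C)[C@@]3(C)O[C@@H]3[C@H]2OC1=O | intermediate
23 | (3R,4S,5R,6S,8S,10S)-13-acetoxy-3-(tert-butyldimethylsilyloxy)-4,5-epoxy-8-hydroxy-1-oxogermacr-7(11)-en-12,6-olide | CC(=O)OCC1=C2[C@@H](O)C[C@H](C)C(=O)C[C@@H](O[Si](C)(C)C(C)(C)C)[C@@]3(C)O[C@@H]3[C@H]2OC1=O | intermediate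
24 | prop-2-yn-1-ol | C#CCO | starting material
25 | 1-methoxy-4-[(prop-2-yn-1-yloxy)methyl]benzene | C#CCOCc1ccc(OC)cc1 | intermediate
26 | {3-[(4-methoxybenzyl)oxy]prop-1-yn-1-yl}lithium | [Li]C#CCOCc1ccc(OC)cc1 | intermediate
27 | methyl 4-[(4-methoxybenzyl)oxy]but-2-ynoate | COC(=O)C#CCOCc1ccc(OC)cc1 | intermediate
28 | methyl (2Z)-4-[(4-methoxybenzyl)oxy]-3-methylbut-2-enoate | COC(=O)/C=C(/C)COCc1ccc(OC)cc1 | intermediate
29 | (2Z)-4-[(4-methoxybenzyl)oxy]-3-methylbut-2-enoic acid | OC(=O)/C=C(/C)COCc1ccc(OC)cc1 | intermediate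
30 | (2Z)-4-[(4-methoxybenzyl)oxy]-3-methylbut-2-enoic 2,4,6-trichlorobenzoic anhydride | O=C(/C=C(/C)COCc1ccc(OC)cc1)OC(=O)c1c(Cl)cc(Cl)cc1Cl | intermediate
31 | (3R,4S,5R,6S,8S,10S)-13-acetoxy-3-(tert-butyldimethylsilyloxy)-4,5-epoxy-8-{[(2Z)-4-(4-methoxybenzyloxy)-3-methylbut-2-enoyl]oxy}-1-oxogermacr-7(11)-en-12,6-olide | CC(=O)OCC1=C2[C@@H](OC(=O)/C=C(/C)COCc4ccc(OC)cc4)C[C@H](C)C(=O)C[C@@H](O[Si](C)(C)C(C)(C)C)[C@@]3(C)O[C@@H]3[C@H]2OC1=O | intermediate
32 | (3R,4R,5R,6S,8S,10S)-13-acetoxy-4,5-epoxy-3-hydroxy-8-{[(2Z)-4-(4-methoxybenzyloxy)-3-methylbut-2-enoyl]oxy}-1-oxogermacr-7(11)-en-12,6-olide | CC(=O)OCC1=C2[C@@H](OC(=O)/C=C(/C)COCc4ccc(OC)cc4)C[C@H](C)C(=O)C[C@@H](O)[C@@]3(C)O[C@@H]3[C@H]2OC1=O | intermediate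
33 | (4S,5R,6S,8S,10S)-13-acetoxy-4,5-epoxy-8-{[(2Z)-4-(4-methoxybenzyloxy)-3-methylbut-2-enoyl]oxy}-1,3-dioxogermacr-7(11)-en-12,6-olide | CC(=O)OCC1=C2[C@@H](OC(=O)/C=C(/C)COCc4ccc(OC)cc4)C[C@H](C)C(=O)CC(=O)[C@@]3(C)O[C@@H]3[C@H]2OC1=O | intermediate
34 | CNP0295642.1, (4S,5R,6S,8S,10S)-13-acetoxy-4,5-epoxy-8-{[(2Z)-4-hydroxy-3-methylbut-2-enoyl]oxy}-1,3-dioxogermacr-7(11)-en-12,6-olide | CC(=O)OCC1=C2[C@@H](OC(=O)/C=C(/C)CO)C[C@H](C)C(=O)CC(=O)[C@@]3(C)O[C@@H]3[C@H]2OC1=O | target

Total step count: 26. Longest linear sequence: 22 steps (steps 1–18 and 23–26); the side chain takes steps 19–22.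

Steps most likely to fail

Step 17. The acyl radical may be reduced by the stannane or lose CO before the slow ten-membered endo closure onto the β-methyl enone, which would leave the chain open. The fallback makes the same C1–C10 bond by polar umpolung and sets out from aldehyde 19, which already holds the C1 formyl group and the C8 propenyl ketone. A triazolium-derived N-heterocyclic carbene, generated with a weak base such as NaOAc at high dilution in toluene, should form the Breslow intermediate at C1 and add it to C10 in an intramolecular Stetter reaction. This gives diketone 22 directly, the route is rejoined at 22, and steps 15 and 16 are not needed. A Stetter closure of this ring size is itself less precedented than the small-ring cases.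

Step 12. The vinylchromium species at C7 may be protonated, or may expel the lactone carboxylate by β-elimination, before it meets the aldehyde, and the hindered tetrasubstituted iodide may react slowly. The fallback sets out from iodide 15 and uses a carbonylative Stille coupling with (E)-tributyl(prop-1-enyl)stannane under CO (Pd2(dba)3, AsPh3, NMP, 50 °C). It builds the propenyl ketone through an acylpalladium species without a carbanionic C7 and should give ketone 18 directly. The route is rejoined at 18 and step 13 is skipped.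

Step 18. Hydride may be delivered to the other face of the C8 carbonyl if the ring reacts through another conformer, which would give the C8 epimer. The fallback sets out from 22: the 8R alcohol F1 from the reduction is esterified with acid 29 under Mitsunobu conditions (PPh3, diisopropyl azodicarboxylate, THF, 0 °C), which inverts C8 and should give ester 31. The route is rejoined at 31.

Further compounds
F0 | step 17 | none | none
F0 | step 12 | none | none
F1 | step 18 | (3R,4S,5R,6S,8R,10S)-13-acetoxy-3-(tert-butyldimethylsilyloxy)-4,5-epoxy-8-hydroxy-1-oxogermacr-7(11)-en-12,6-olide | CC(=O)OCC1=C2[C@H](O)C[C@H](C)C(=O)C[C@@H](O[Si](C)(C)C(C)(C)C)[C@@]3(C)O[C@@H]3[C@H]2OC1=O
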